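**Retrosynthetic overview**

1. Diaryl ether C–O bond (made last): the target is the 4-O-5' dehydrodimer of (3S,4S)-arctigenin, so it is cut into two identical molecules of that phenol. One is iodinated in the flask at C5 and the other O-arylates it under copper catalysis.
2. C3–CH2Ar bond of each lactone: enolate of (S)-β-(3,4-dimethoxybenzyl)-γ-butyrolactone plus O-benzylvanillin (aldol, then hydrogenolysis of both benzylic C–O bonds).
3. Lactone: from the Stobbe half-ester of veratraldehyde and dimethyl succinate. C4 is set by asymmetric hydrogenation, C3 by substrate control (3,4-trans).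
4. Ring order: the γ-butyrolactone is the only ring built (once, in step 3). All arenes are bought, and the two lactone units are united last through the ether oxygen.

Stereochemical reading of the target: both lactone units are (3S,4S) (3,4-trans), the mirror-image series of natural (−)-arctigenin, so the monomer is made by catalysis and not taken from the natural product.

Assumption: [Rh(cod)((R,R)-Et-DuPhos)]BF4 is taken to give the (S)-succinate (the (S,S) complex giving (R)); the sense is checked by chiral HPLC and rotation at lactone 6, and the mirror-image complex is used if it proves opposite.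

**Route**

Step 1
Reactants: 1 3,4-dimethoxybenzaldehyde; 2 dimethyl succinate
Product: 3 (E)-4-(3,4-dimethoxyphenyl)-3-(methoxycarbonyl)but-3-enoic acid
Conditions: NaOMe (1.5 equiv), MeOH, reflux; then 2 M HCl
Reagents that add atoms: none
Why: Stobbe condensation; the succinate enolate adds to the aldehyde, the aldolate lactonises onto the distal ester and E1cB ring opening gives the (E)-alkylidene half-ester as its carboxylate, which drives the reaction and differentiates the two carboxyl groups.

Step 2
Reactants: 3 (E)-4-(3,4-dimethoxyphenyl)-3-(methoxycarbonyl)but-3-enoic acid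
Product: 4 (3S)-4-(3,4-dimethoxyphenyl)-3-(methoxycarbonyl)butanoic acid
Conditions: [Rh(cod)((R,R)-Et-DuPhos)]BF4 (0.2 mol%), NaOMe (10 mol%), H2 (5 bar), MeOH, 25 °C
Reagents that add atoms: none
Why: Rhodium–bisphospholane asymmetric hydrogenation of a Stobbe-type β-aryl itaconate half-ester; the carboxylate chelates monovalent rhodium beside the alkene and the C2-symmetric ligand selects one enantioface, setting the (S) centre that becomes lactone C4 (expected ≥ 95% ee).

Step 3
Reactants: 4 (3S)-4-(3,4-dimethoxyphenyl)-3-(methoxycarbonyl)butanoic acid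
Product: 6 (4S)-4-[(3,4-dimethoxyphenyl)methyl]oxolan-2-one, via potassium hydroxy-carboxylate 5 (not isolated)
Conditions: KOH (1.0 equiv), EtOH; CaCl2 (1.5 equiv), NaBH4 (3 equiv), −10 → 25 °C; then 3 M HCl, 25 °C
Reagents that add atoms: none
Why: Chemoselective ester reduction by Ca(BH4)2 formed in the flask (the carboxylate is inert to borohydride), then acid-promoted lactonisation closes the only new ring; the stereocentre is not touched.

Step 4
Reactants: 6 (4S)-4-[(3,4-dimethoxyphenyl)methyl]oxolan-2-one; 7 4-(benzyloxy)-3-methoxybenzaldehyde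
Product: 9 (3R,4S)-3-[(4-benzyloxy-3-methoxyphenyl)(hydroxy)methyl]-4-[(3,4-dimethoxyphenyl)methyl]oxolan-2-one (3,4-trans; both carbinol epimers), via lithium enolate 8 (not isolated)
Conditions: LiN(iPr)2 (1.1 equiv), THF, −78 °C; then 7 (1.1 equiv), −78 °C, 1 h; AcOH quench at −78 °C
Reagents that add atoms: none
Why: Aldol addition of a lactone lithium enolate; the aldehyde attacks the enolate face anti to the C4 benzyl group, giving the 3,4-trans lactone (dr typically ≥ 95:5), while the carbinol centre forms as a mixture and is erased in step 5 (the 3R label reflects only the CIP priority of the CH(OH)Ar group).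

Step 5
Reactants: 9 (3R,4S)-3-[(4-benzyloxy-3-methoxyphenyl)(hydroxy)methyl]-4-[(3,4-dimethoxyphenyl)methyl]oxolan-2-one
Product: 10 (3S,4S)-4-[(3,4-dimethoxyphenyl)methyl]-3-[(4-hydroxy-3-methoxyphenyl)methyl]oxolan-2-one [(3S,4S)-arctigenin]
Conditions: H2 (3 bar), Pd/C (10 wt%), AcOH, HClO4 (5 mol%), 25 °C
Reagents that add atoms: none
Why: Palladium-catalysed hydrogenolysis; the benzyl ether and the acid-activated, p-oxygenated benzylic C–OH (benzylic cation or quinone methide) are cleaved in one operation, C3 and C4 are not involved, and trans is also the thermodynamic arrangement.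

Step 6
Reactants: 10 (3S,4S)-arctigenin (two molecules)
Product: 12 4-O-5' dehydrodimer of (3S,4S)-arctigenin (the target), via 5-iodo-(3S,4S)-arctigenin 11 (not isolated)
Conditions: I2 (0.35 equiv), Cs2CO3 (2.5 equiv), 3 Å molecular sieves, DMF, 0 → 25 °C, 1 h; then CuI (10 mol%), N,N-dimethylglycine (30 mol%), 90 °C, argon; 1 M HCl work-up, unreacted 10 recovered
Reagents that add atoms: none
Why: Proposed new method: a one-pot iodine-relay dehydrogenative 4-O-5' homocoupling of an unprotected 4-alkylguaiacol, in which the cesium phenoxide of 10 is first iodinated by a deficit of I2 only at C5 (ortho to O−; para is blocked and the veratryl rings are inert to I2), so that about one third of the material becomes iodophenoxide 11 beside an excess of parent phenoxide, and CuI/N,N-dimethylglycine then turns the less hindered, more basic phenoxide of 10 into a monovalent copper aryloxide that inserts into the C–I bond of 11 (the neighbouring O− can hold copper next to the C–I bond, as the ortho-carboxylate does in the Hurtley reaction) and closes the C–O bond by reductive elimination from trivalent copper; because the ether bond is made by aryl halide substitution and not through phenoxyl radicals, the 5,5' C–C dimer that dominates oxidative couplings of guaiacols cannot form, the product phenol (flanked by OAr and OMe, no free ortho or para C–H) cannot enter the relay again, and no stereocentre is created (C3 can only equilibrate to the favoured trans lactone); the closest known chemistry is base-mediated ortho-iodination of phenols, ligand-accelerated Ullmann diaryl ether synthesis with O-protected ortho-halophenols, and the copper/methoxide conversion of unprotected 5-bromovanillin into syringaldehyde, whereas cross-coupling of a free ortho-iodophenol with its own parent phenol has not been shown.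

**Compound list**

1 | 3,4-dimethoxybenzaldehyde (veratraldehyde) | COc1ccc(C=O)cc1OC | starting material
2 | dimethyl succinate | COC(=O)CCC(=O)OC | starting material
3 | (E)-4-(3,4-dimethoxyphenyl)-3-(methoxycarbonyl)but-3-enoic acid | COC(=O)/C(=C/c1ccc(OC)c(OC)c1)CC(=O)O | intermediate
4 | (3S)-4-(3,4-dimethoxyphenyl)-3-(methoxycarbonyl)butanoic acid | COC(=O)[C@@H](Cc1ccc(OC)c(OC)c1)CC(=O)O | intermediate
5 | potassium (3S)-4-(3,4-dimethoxyphenyl)-3-(hydroxymethyl)butanoate (formed in the flask in step 3) | OC[C@@H](Cc1ccc(OC)c(OC)c1)CC(=O)[O-].[K+] | intermediate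
6 | (4S)-4-[(3,4-dimethoxyphenyl)methyl]oxolan-2-one | O=C1C[C@H](Cc2ccc(OC)c(OC)c2)CO1 | intermediate
7 | 4-(benzyloxy)-3-methoxybenzaldehyde (O-benzylvanillin) | COc1cc(C=O)ccc1OCc1ccccc1 | starting material
8 | lithium enolate of 6, lithium (4S)-4-[(3,4-dimethoxyphenyl)methyl]-4,5-dihydrofuran-2-olate (formed in the flask in step 4) | [Li+].[O-]C1=C[C@H](Cc2ccc(OC)c(OC)c2)CO1 | intermediate
9 | (3R,4S)-3-[(4-benzyloxy-3-methoxyphenyl)(hydroxy)methyl]-4-[(3,4-dimethoxyphenyl)methyl]oxolan-2-one (3,4-trans, carbinol epimer mixture) | COc1ccc(C[C@@H]2COC(=O)[C@H]2C(O)c2ccc(OCc3ccccc3)c(OC)c2)cc1OC | intermediate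
10 | (3S,4S)-4-[(3,4-dimethoxyphenyl)methyl]-3-[(4-hydroxy-3-methoxyphenyl)methyl]oxolan-2-one [(3S,4S)-arctigenin] | COc1ccc(C[C@@H]2COC(=O)[C@H]2Cc2ccc(O)c(OC)c2)cc1OC | intermediate
11 | (3S,4S)-4-[(3,4-dimethoxyphenyl)methyl]-3-[(4-hydroxy-3-iodo-5-methoxyphenyl)methyl]oxolan-2-one (formed in the flask in step 6) | COc1ccc(C[C@@H]2COC(=O)[C@H]2Cc2cc(I)c(O)c(OC)c2)cc1OC | intermediate
12 | (3S,4S)-4-[(3,4-dimethoxyphenyl)methyl]-3-[[4-[5-[[(3S,4S)-4-[(3,4-dimethoxyphenyl)methyl]-2-oxooxolan-3-yl]methyl]-2-hydroxy-3-methoxyphenoxy]-3-methoxyphenyl]methyl]oxolan-2-one | COc1ccc(C[C@@H]2COC(=O)[C@H]2Cc2ccc(Oc3cc(C[C@@H]4C(=O)OC[C@H]4Cc4ccc(OC)c(OC)c4)cc(OC)c3O)c(OC)c2)cc1OC | target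

**Step count**

Total steps: 6. Longest linear sequence: 6 (fully linear; step 6 joins two molecules of 10).

**Three steps most likely to fail, with fallbacks**

Step 6 (the proposed new coupling). Likely failure modes: slow copper insertion into the anionic, electron-rich ring of 11; 11 acting as the nucleophile (iodinated dimer, then dibenzodioxin); or loss of iodine from 11 (harmless, returns 10). The fallback uses only known chemistry, sets out from 10 and comes back at 12. All of one portion of 10 is iodinated (I2, Cs2CO3, MeCN, 0 °C) and the iodophenol 11 is isolated. Its phenol is benzylated (BnBr, K2CO3, DMF) to give (3S,4S)-3-[(4-benzyloxy-3-iodo-5-methoxyphenyl)methyl]-4-[(3,4-dimethoxyphenyl)methyl]oxolan-2-one F1. F1 is coupled with a second portion of 10 (1.5 equiv) under standard Ullmann ether conditions (CuI, N,N-dimethylglycine, Cs2CO3, dioxane, 90 °C) to the mono-O-benzyl ether of the target F2. Neutral hydrogenolysis (H2, Pd/C, EtOAc/EtOH) then gives 12.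

Step 5 (hydrogenolysis of the benzylic alcohol). Acid may dehydrate 9 to the α-benzylidene lactone, whose hydrogenation gives mainly the 3,4-cis lactone, or retro-aldol cleavage may lower the yield. The fallback replaces the aldol/hydrogenolysis pair by enolate alkylation; it sets out from 6 (with 7 as the source of the electrophile) and comes back at 10. Aldehyde 7 is reduced (NaBH4, MeOH) to (4-benzyloxy-3-methoxyphenyl)methanol F3 (also purchasable) and converted with PBr3 (Et2O, 0 °C) into 4-benzyloxy-3-methoxybenzyl bromide F4. Lithium enolate 8 (LiN(iPr)2, THF, −78 °C) is alkylated with F4 anti to the C4 substituent to give (3S,4S)-3-[(4-benzyloxy-3-methoxyphenyl)methyl]-4-[(3,4-dimethoxyphenyl)methyl]oxolan-2-one F5. Neutral debenzylation (H2, Pd/C, EtOAc) gives 10 with no benzylic alcohol ever present.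

Step 2 (asymmetric hydrogenation). The trisubstituted β-aryl alkene may give insufficient ee, or the E/Z content of 3 may erode it. The fallback sets the centre with a chiral auxiliary instead of a catalyst; it sets out from 1 and comes back at 6.
- Knoevenagel–Doebner condensation of 1 (malonic acid, pyridine, piperidine cat., 100 °C) gives (E)-3-(3,4-dimethoxyphenyl)prop-2-enoic acid F6.
- Hydrogenation (H2, Pd/C, EtOAc) gives 3-(3,4-dimethoxyphenyl)propanoic acid F7 (also a catalogue compound).
- (COCl)2 with catalytic DMF gives 3-(3,4-dimethoxyphenyl)propanoyl chloride F8.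
- F8 acylates (4R)-4-benzyl-1,3-oxazolidin-2-one (n-BuLi, THF, −78 °C) to (4R)-4-benzyl-3-[3-(3,4-dimethoxyphenyl)propanoyl]-1,3-oxazolidin-2-one F9.
- Evans alkylation (NaN(SiMe3)2, THF, −78 °C; tert-butyl bromoacetate) gives tert-butyl (3S)-3-{[(4R)-4-benzyl-2-oxo-1,3-oxazolidin-3-yl]carbonyl}-4-(3,4-dimethoxyphenyl)butanoate F10, the electrophile entering anti to the auxiliary benzyl group.
- LiBH4 (THF, 1 equiv MeOH, 0 °C) removes the auxiliary reductively to tert-butyl (3S)-4-(3,4-dimethoxyphenyl)-3-(hydroxymethyl)butanoate F11.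
- TsOH (cat.) in toluene at 80 °C lactonises F11 to 6.

**Further compounds**

F1 | step 6 | (3S,4S)-3-[(4-benzyloxy-3-iodo-5-methoxyphenyl)methyl]-4-[(3,4-dimethoxyphenyl)methyl]oxolan-2-one | COc1ccc(C[C@@H]2COC(=O)[C@H]2Cc2cc(I)c(OCc3ccccc3)c(OC)c2)cc1OC
F2 | step 6 | mono-O-benzyl ether of 12 (benzyl on the phenolic oxygen) | COc1ccc(C[C@@H]2COC(=O)[C@H]2Cc2ccc(Oc3cc(C[C@@H]4C(=O)OC[C@H]4Cc4ccc(OC)c(OC)c4)cc(OC)c3OCc3ccccc3)c(OC)c2)cc1OC
F3 | step 5 | (4-benzyloxy-3-methoxyphenyl)methanol | COc1cc(CO)ccc1OCc1ccccc1
F4 | step 5 | 4-benzyloxy-3-methoxybenzyl bromide | COc1cc(CBr)ccc1OCc1ccccc1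
F5 | step 5 | (3S,4S)-3-[(4-benzyloxy-3-methoxyphenyl)methyl]-4-[(3,4-dimethoxyphenyl)methyl]oxolan-2-one | COc1ccc(C[C@@H]2COC(=O)[C@H]2Cc2ccc(OCc3ccccc3)c(OC)c2)cc1OC
F6 | step 2 | (E)-3-(3,4-dimethoxyphenyl)prop-2-enoic acid | COc1ccc(/C=C/C(=O)O)cc1OC
F7 | step 2 | 3-(3,4-dimethoxyphenyl)propanoic acid | COc1ccc(CCC(=O)O)cc1OC
F8 | step 2 | 3-(3,4-dimethoxyphenyl)propanoyl chloride | COc1ccc(CCC(=O)Cl)cc1OC
F9 | step 2 | (4R)-4-benzyl-3-[3-(3,4-dimethoxyphenyl)propanoyl]-1,3-oxazolidin-2-one | COc1ccc(CCC(=O)N2[C@H](Cc3ccccc3)COC2=O)cc1OC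
F10 | step 2 | tert-butyl (3S)-3-{[(4R)-4-benzyl-2-oxo-1,3-oxazolidin-3-yl]carbonyl}-4-(3,4-dimethoxyphenyl)butanoate | COc1ccc(C[C@@H](CC(=O)OC(C)(C)C)C(=O)N2[C@H](Cc3ccccc3)COC2=O)cc1OC
F11 | step 2 | tert-butyl (3S)-4-(3,4-dimethoxyphenyl)-3-(hydroxymethyl)butanoate | COc1ccc(C[C@@H](CC(=O)OC(C)(C)C)CO)cc1OC
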